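- Don't read the equivalents of coupling partner as the yield at 80 min. In Tuesday's, Thursday's and Friday's, charged below one equivalent, coupling partner is the limiting reagent and the equivalents give a ceiling, and your next decision is whether such a flask can be judged finished at that time.

| flask | substrate | coupling partner | free catalyst | remark | time |
|---|---|---|---|---|---|
| south-west | 0.10 M (in portions, 3) | 0.094 equiv | 3.1 mol% | run made earlier; portions every 2.5 min |  |
| north-west | 0.10 M (in portions, 3) | 1.2 equiv | 3.1 mol% | run made earlier; portions every 2.5 min |  |
| Thursday's | 0.10 M (in portions, 3) | 0.170 equiv | 3.1 mol% | the portions of substrate follow each other after 2.5 min, the first at the start | 80 min |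
| Monday's | 0.10 M (in portions, 3) | 1.50 equiv | 3.1 mol% | the portions of substrate follow each other after 2.5 min, the first at the start | 80 min |
| Tuesday's | 0.10 M (in portions, 3) | 0.500 equiv | 3.1 mol% | the portions of substrate follow each other after 2.5 min, the first at the start | 80 min |
| Wednesday's | 0.10 M (in portions, 3) | 1.00 equiv | 3.1 mol% | the portions of substrate follow each other after 2.5 min, the first at the start | 80 min |
| Friday's | 0.10 M (in portions, 3) | 0.120 equiv | 3.1 mol% | the portions of substrate follow each other after 2.5 min, the first at the start | 80 min |

- south-west (time / min: product / %, substrate / %): 3.00: 0.9, 62.5; 5.00: 2.9, 57.4; 8.00: 6.0, 89.2; 15.0: 8.8, 86.8; 25.0: 9.9, 89.3; 40.0: 9.1, 86.9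
- north-west (time / min: product / %, substrate / %): 6.00: 14.4, 82.6; 12.0: 29.0, 69.9; 20.0: 39.4, 58.5; 25.0: 46.7, 51.3; 30.0: 48.2, 47.4; 40.0: 57.1, 38.6

(readings scatter by 1 percentage point)

- all flasks from highest to lowest amount of product, in percent of the substrate charged, at 80 min (Thursday's / Monday's / Tuesday's / Wednesday's / Friday's)
- the amount of product, in percent of the substrate charged of the flask you put first, at 80 min
- the amount of product, in percent of the substrate charged of the flask you put last, at 80 min

- The south-west run stands near 9.9 % on a charge of 0.094 equiv, so I take the ceiling as the charge of partner. In a flask short of partner, like the south-west run with 0.094 equiv, I assume that the catalyst rests as catalyst intermediate A (the resting state), which leaves 96.9 % of substrate free to become product.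
- My assumption is that returning product competes with substrate for free catalyst, so with scarce partner the product rate is g × partner × substrate/product.
- The south-west readings at 5.00 min and 15.0 min give 0.0184 min⁻¹ for g, the clock constant. It is a rough reading, because 8.8 % lies close to the ceiling and the scatter is 1 percentage point.
- Integrated, with ceiling L, free substrate S, fraction of partner left x and product P = L(1 − x), the rule reads: g × time since the last portion = [−L·ln x + S·ln(1 − P/S)] / (S − L).
- For Friday's, 0.674 % of the partner is left after 35.2 min, so I commit to its ceiling of 0.120 as a fraction, about 12.0 %.
- For Tuesday's, 8.21 % of the partner is left after 77.7 min, with product at 45.9 %. Don't count this flask as finished at 80 min.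
- The clock is built for scarce partner, so it says nothing of Monday's or Wednesday's. The north-west run already shows 57.1 % at 40.0 min, above Tuesday's ceiling, so I rank the flasks by charge of partner.
- The forecast gives Monday's > Wednesday's > Tuesday's > Thursday's > Friday's, with 76 % (70 % to 82 %) and 12 % (11.3 % to 12.3 %), and says the lower flasks “run to their partner limits”, which for Tuesday's means 50 % against my 45.9 %.

    catalyst intermediate B ⇌ free catalyst + product (K = 0.0326 M, k = 0.191 s⁻¹)
    substrate + free catalyst → catalyst intermediate A (k = 0.508 M⁻¹ s⁻¹)
    coupling partner + catalyst intermediate A ⇌ catalyst intermediate B (K = 8.66 M⁻¹, k = 332 M⁻¹ s⁻¹)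

- The flasks give Monday's > Wednesday's > Tuesday's > Thursday's > Friday's, with 76.8 % first and 12.0 % last. In Tuesday's, at 5.00 min, substrate was turning free catalyst, still 37.7 % of the catalyst, into catalyst intermediate A while 80.3 % of the partner remained. At 80.0 min, catalyst intermediate A held 95.0 % of the catalyst, product stood at 46.2 % and 7.3 % of the partner remained, a state the clock places at 83.4 min. A neighbour of Friday's charged with 0.200 equiv ends at 20.0 % with 0.19 % of its partner unbound, and the clock places that at 77.7 min.

The readings were computed with constants of no real substance; scatter was added.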